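(The runs were computed with made-up constants, and the scatter is random.)

The reckoning follows the left-handed substrate rather than the yield: the substrates are the limiting reagent in this flask, with 0.200 M together against 0.400 M of solid reagent, and their balance shows whether exchange is at work.

| flask | left-handed substrate | right-handed substrate | solid reagent | catalyst | added ligand | remark | time |
|---|---|---|---|---|---|---|---|
| south-east | 0.10 M | 0.10 M | 0.56 M | 2 mM | 8 mM | run made earlier |  |
| east | 0.10 M | 0.10 M | 0.88 M | 2 mM | 8 mM | run made earlier |  |
| flask | 0.10 M | 0.10 M | 0.400 M | 2.0 mM | 8.0 mM |  | 3.0 d |

- south-east (time / d: left-handed product / %, right-handed product / %): 0.250: 2.6, 0; 0.500: 4.5, 3.2; 1.25: 16.0, 5.9; 3.00: 31.6, 15.3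
- east (time / d: left-handed product / %, right-handed product / %): 0.833: 9.4, 5.0; 1.67: 19.4, 8.9; 2.50: 27.4, 12.2; 3.00: 31.9, 15.2

(standard deviation of a reading: 1 percentage point)

- left-handed product and right-handed product together, in percent of the left-handed substrate and right-handed substrate charged together, at 3.0 d
- excess of left-handed product over right-handed product in the product at 3.0 d
- whether the exchange between left-handed substrate and right-handed substrate keeps pace with the reaction: how far the product's excess at 3.0 d gets from its value without exchange to its value with instant exchange (above 80% keeps pace, below 20% hardly takes part, else lags behind)

- catalyst is single-handed; left-handed substrate and right-handed substrate are mirror images of each other, charged as a racemate, each of them at the stated concentration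
- given per volume of solution although it is solid: solid reagent
- at the start none of the solid reagent is in solution
- an excess is the difference of the two amounts in percent of their sum
- an excess is below zero if the other one leads

The south-east and east runs end alike at 3.00 d, despite their different solid charges. The means are 31.8% of left-handed product and 15.2% of right-handed product, in percent of both substrates charged. The left-handed product leads in both runs under the single-handed catalyst.

Without exchange, each product draws on its own substrate. These means would then leave 18.2% of left-handed substrate against 34.8% of right-handed substrate, about half, and the product ratio would sink as the run went on. Yet the east ratio reads 1.88 at 0.833 d and 2.10 at 3.00 d, higher, though each reading carries a scatter of 1 percentage point.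

So this reckoning takes the two substrates as staying equal, which is dynamic kinetic resolution. The right-handed substrate must then hand over half the product difference. As a part of the left-handed product this is 26.0%, the transfer share. Left-handed substrate remaining is then half the charge minus the left-handed product times one minus that share.

For the flask, this reckoning carries over a yield of 47.0%, which takes 0.0940 M of solid reagent, and an excess of 35.3%. The forecast says 46.5%, slightly lower, with an excess of 35% and an exchange that keeps pace: “The scatter makes this only moderately decisive, but it points to exchange keeping pace.”

The flask gives 45.1% at an excess of 38.2%, and its exchange keeps pace, at 99.3% of the way from the excess without exchange to the excess with instant exchange.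

    partner + catalyst + left-handed substrate → catalyst + left-handed product (k = 7.39 M⁻² min⁻¹)
    partner + catalyst + right-handed substrate → catalyst + right-handed product (k = 3.30 M⁻² min⁻¹)
    left-handed substrate ⇌ right-handed substrate (k = 0.0348 min⁻¹)
    catalyst + added ligand ⇌ idle complex (K = 300 M⁻¹, k = 2.00 M⁻¹ min⁻¹)
    solid reagent ⇌ partner, rate k5*(cs5 - [partner]) while solid is left; crystals form when [partner] > cs5 (solubility = 42.0 mM, k = 0.00922 min⁻¹)

Carried to this flask, the transfer share turns 31.2% of left-handed product into 26.9% of left-handed substrate remaining; the flask holds 27.4%. The neighbour with 8.0 × 10⁻⁴ M of catalyst, other charges and time held, reaches 20.5% at an excess of 38.2%. The same reckoning on its 14.2% of left-handed product gives 39.5% of left-handed substrate remaining, and that neighbour holds 39.7%.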